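## Retrosynthetic overview

1. Ring numbering: C1 = quaternary carbon (Me, side chain), C2 = CH with the hydroxypropyl chain, C3 = alkylidene carbon, C4 and C5 = CH2, C6 = C(Me)OH. The enal comes from MnO2 oxidation of a (Z)-allylic alcohol, and the C1 side chain from C-alkylation of a ring CH2SO2Ph group with (2E,6E)-farnesyl bromide followed by desulfonylation.
2. The (Z)-tetrasubstituted C3 alkene comes from a C3 ring ketone: enol triflate, Negishi coupling to a 1,3-diene, then stereospecific 1,4-hydrogenation.
3. The only ring, cyclohexane C1–C6, is closed through the C6–C1 bond by a SmI2 ketyl–olefin cyclisation (6-exo) of an acyclic hydroxy ketone. This creates the quaternary carbon C1 and the tertiary carbinol C6 in one event, both relayed from C2.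
4. Enabling feature: C6 is a methyl carbinol (a latent methyl ketone) bonded to C1, and C1 carries a CH2 group. C1 can therefore be the β-carbon of a vinyl sulfone C1=CH–SO2Ph, tethered to the ketone through C2–C5. The sulfonyl group cis to the stereocentre C2 transmits its configuration and later serves as the handle for the farnesyl chain.
5. The acyclic precursor comes from an Evans syn aldol (acyl unit from δ-valerolactone, dioxolane aldehyde), alkyne formation, anti iodosulfonylation and methylation with retention.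

Key step: step 12

Assumption: the target is read as iridal with ring centres C1 (S), C2 (R), C6 (S) and a (Z)-enal. δ-Valerolactone, (R)-4-benzyl-1,3-oxazolidin-2-one, 2-(2-bromoethyl)-2-methyl-1,3-dioxolane, 2-bromoprop-2-en-1-ol and isomerically pure (2E,6E)-farnesyl bromide are taken as purchased.

## Route

Step 1
Reactants: 1 δ-valerolactone (tetrahydro-2H-pyran-2-one)
Product: 4 5-[(tert-butyldiphenylsilyl)oxy]pentanoic acid, via potassium 5-hydroxypentanoate 2 (not isolated), via silyl ester 3 (not isolated)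
Conditions: KOH, MeOH–H2O, rt, evaporate; t-BuPh2SiCl (2.2 equiv), imidazole, DMF, rt; AcOH–THF–H2O, rt
Reagents that add atoms: potassium hydroxide [K+].[OH-]; tert-butyl(chloro)diphenylsilane CC(C)(C)[Si](Cl)(c1ccccc1)c1ccccc1
Why: Saponification of the lactone, silylation of both oxygens and selective hydrolysis of the labile silyl ester is a standard lactone-opening and protection sequence that should give the acid with a robust primary silyl ether (no stereocentre).

Step 2
Reactants: 4 5-[(tert-butyldiphenylsilyl)oxy]pentanoic acid; 5 (R)-4-benzyl-1,3-oxazolidin-2-one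
Product: 7 (R)-4-benzyl-3-{5-[(tert-butyldiphenylsilyl)oxy]pentanoyl}-1,3-oxazolidin-2-one, via mixed pivalic anhydride 6 (not isolated)
Conditions: t-BuCOCl, Et3N, THF, −20 °C; then 5, LiCl, rt
Reagents that add atoms: none
Why: Mixed-anhydride N-acylation of the oxazolidinone activated by LiCl and Et3N should give the imide; its only stereocentre is bought with the auxiliary.

Step 3
Reactants: 8 2-(2-bromoethyl)-2-methyl-1,3-dioxolane
Product: 10 3-(2-methyl-1,3-dioxolan-2-yl)propanal, via Grignard reagent 9 (not isolated)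
Conditions: Mg, THF, 25–30 °C; DMF, 0 °C; aq. NH4Cl
Reagents that add atoms: N,N-dimethylformamide CN(C)C=O
Why: Formylation of a Grignard reagent with DMF (Bouveault aldehyde synthesis) should give the aldehyde, and the buffered work-up leaves the dioxolane intact.

Step 4
Reactants: 7 (R)-4-benzyl-3-{5-[(tert-butyldiphenylsilyl)oxy]pentanoyl}-1,3-oxazolidin-2-one; 10 3-(2-methyl-1,3-dioxolan-2-yl)propanal
Product: 12 (R)-4-benzyl-3-[(2R,3S)-2-{3-[(tert-butyldiphenylsilyl)oxy]propyl}-3-hydroxy-5-(2-methyl-1,3-dioxolan-2-yl)pentanoyl]-1,3-oxazolidin-2-one, via dibutylboron (Z)-enolate 11 (not isolated)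
Conditions: n-Bu2BOTf, i-Pr2NEt, CH2Cl2, −78 → 0 °C; 10, −78 → 0 °C; pH 7 buffer, MeOH, H2O2, 0 °C
Reagents that add atoms: none
Why: Evans syn aldol reaction: the (Z)-boron enolate should add to the aldehyde through a chair Zimmerman–Traxler transition state on the face away from the benzyl group of the (R)-auxiliary, which sets C2 (R) and the C3 carbinol (S) in one event.

Step 5
Reactants: 12 the syn aldol imide
Product: 13 (2R,3S)-2-{3-[(tert-butyldiphenylsilyl)oxy]propyl}-3-hydroxy-N-methoxy-N-methyl-5-(2-methyl-1,3-dioxolan-2-yl)pentanamide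
Conditions: MeONHMe·HCl, AlMe3, THF, −20 → 0 °C; aq. Rochelle salt
Reagents that add atoms: N,O-dimethylhydroxylamine hydrochloride CNOC.Cl
Why: Transamination of the β-hydroxy imide with the aluminium amide of N,O-dimethylhydroxylamine (Weinreb amide formation) is assisted by the free hydroxyl group and should release the auxiliary without epimerising C2.

Step 6
Reactants: 13 the hydroxy Weinreb amide
Product: 14 (2R,3S)-2-{3-[(tert-butyldiphenylsilyl)oxy]propyl}-N-methoxy-N-methyl-5-(2-methyl-1,3-dioxolan-2-yl)-3-[(triethylsilyl)oxy]pentanamide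
Conditions: Et3SiCl, imidazole, DMF, 0 °C → rt
Reagents that add atoms: chlorotriethylsilane CC[Si](Cl)(CC)CC
Why: Silylation of the secondary alcohol with a silyl chloride and imidazole should protect the C3 hydroxyl for the hydride and alkyne-forming steps.

Step 7
Reactants: 14 the silylated Weinreb amide
Product: 15 (2R,3S)-2-{3-[(tert-butyldiphenylsilyl)oxy]propyl}-5-(2-methyl-1,3-dioxolan-2-yl)-3-[(triethylsilyl)oxy]pentanal
Conditions: i-Bu2AlH, THF, −78 °C; aq. Rochelle salt
Reagents that add atoms: none
Why: Reduction of a Weinreb amide with i-Bu2AlH stops at the chelated aluminium hemiaminal, so the aldehyde should be released only on work-up, without over-reduction or epimerisation at C2.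

Step 8
Reactants: 15 the α-branched aldehyde
Product: 16 (3S,4S)-3-{3-[(tert-butyldiphenylsilyl)oxy]propyl}-6-(2-methyl-1,3-dioxolan-2-yl)-4-[(triethylsilyl)oxy]hex-1-yne
Conditions: dimethyl (1-diazo-2-oxopropyl)phosphonate, K2CO3, MeOH, 0 °C → rt
Reagents that add atoms: dimethyl (1-diazo-2-oxopropyl)phosphonate COP(=O)(OC)C(=[N+]=[N-])C(C)=O
Why: Ohira–Bestmann homologation (a Seyferth–Gilbert type reaction) should convert the aldehyde into the terminal alkyne under mild carbonate conditions that normally preserve an α-stereocentre.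

Step 9
Reactants: 16 the terminal alkyne
Product: 17 (1E,3R,4S)-3-{3-[(tert-butyldiphenylsilyl)oxy]propyl}-2-iodo-6-(2-methyl-1,3-dioxolan-2-yl)-1-(phenylsulfonyl)-4-[(triethylsilyl)oxy]hex-1-ene
Conditions: PhSO2Na, I2, EtOAc–H2O, visible light, rt
Reagents that add atoms: sodium benzenesulfinate [Na+].[O-]S(=O)c1ccccc1; iodine II
Why: Radical iodosulfonylation of a terminal alkyne: the sulfonyl radical adds to the terminal carbon and iodine is transferred to the opposite side, which should give the (E)-β-iodovinyl sulfone regio- and stereoselectively.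

Step 10
Reactants: 17 the (E)-β-iodovinyl sulfone
Product: 18 (1Z,3S,4S)-3-{3-[(tert-butyldiphenylsilyl)oxy]propyl}-2-methyl-6-(2-methyl-1,3-dioxolan-2-yl)-1-(phenylsulfonyl)-4-[(triethylsilyl)oxy]hex-1-ene
Conditions: MeZnCl, Pd(PPh3)4 (5 mol%), THF, rt
Reagents that add atoms: methylzinc chloride C[Zn]Cl
Why: Negishi coupling of an alkenyl iodide proceeds with retention of geometry, so the methyl group should enter trans to sulfur and the sulfonyl group stays cis to C2 ((Z)-isomer).

Step 11
Reactants: 18 the (Z)-vinyl sulfone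
Product: 19 (5S,6S,7Z)-6-{3-[(tert-butyldiphenylsilyl)oxy]propyl}-5-hydroxy-7-methyl-8-(phenylsulfonyl)oct-7-en-2-one
Conditions: 1 M aq. HCl–THF (1:4), rt
Reagents that add atoms: water O
Why: Acid-catalysed hydrolysis should remove the dioxolane and the triethylsilyl ether in one operation, while the primary tert-butyldiphenylsilyl ether and the vinyl sulfone are stable to dilute acid.

Step 12
Reactants: 19 the acyclic hydroxy ketone with the (Z)-vinyl sulfone
Product: 20 (1S,2S,3S,4S)-3-{3-[(tert-butyldiphenylsilyl)oxy]propyl}-1,2-dimethyl-2-[(phenylsulfonyl)methyl]cyclohexane-1,4-diol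
Conditions: SmI2 (2.5 equiv), HMPA (10 equiv), t-BuOH (2 equiv), THF, −78 → −20 °C, slow addition of 19
Reagents that add atoms: none
Why: Single-electron reduction of the C6 methyl ketone by SmI2–HMPA gives a samarium ketyl that adds to C1, the β-carbon of the vinyl sulfone; the α-sulfonyl radical is then reduced by a second SmI2 and protonated by t-BuOH. The closest known reaction type is the SmI2-promoted ketone–activated-alkene (ketyl–olefin) cyclisation onto unsaturated esters and vinyl sulfones, including cases that form quaternary carbons. The cyclohexane ring C1–C6 closes in the 6-exo-trig mode through a chair transition state in which the C2 side chain and the C3 hydroxyl are equatorial. C1 is controlled by allylic 1,3-strain: the sulfonyl group cis to C2 holds the C2–H bond in the alkene plane, so the tethered ketyl reaches only the face anti to the C2 side chain, which leaves CH2SO2Ph equatorial and trans to that chain and the methyl axial. C6 is controlled by the bulky HMPA-solvated O–Sm group, which takes the equatorial site remote from the sulfonyl group, so that OH ends trans to CH2SO2Ph and cis to the C1 methyl, while C2 and C3 are not touched. The step needs 6-exo attack at the fully substituted C1 in preference to simple reduction of the ketone or the alkene, which is secured by the polarity match of the nucleophilic ketyl with the electron-poor β-carbon, the six-atom tether and the low temperature.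

Step 13
Reactants: 20 the ring diol
Product: 21 (2S,3S,4S)-2-{3-[(tert-butyldiphenylsilyl)oxy]propyl}-4-hydroxy-3,4-dimethyl-3-[(phenylsulfonyl)methyl]cyclohexan-1-one
Conditions: Dess–Martin periodinane, CH2Cl2, 0 °C → rt
Reagents that add atoms: none
Why: Dess–Martin oxidation should convert the secondary C3 alcohol into the ketone and cannot oxidise the tertiary C6 alcohol; the equatorial C2 side chain is also the thermodynamically preferred epimer next to the new carbonyl group.

Step 14
Reactants: 21 the hydroxy ketone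
Product: 22 (4S,5S,6S)-6-{3-[(tert-butyldiphenylsilyl)oxy]propyl}-4-hydroxy-4,5-dimethyl-5-[(phenylsulfonyl)methyl]cyclohex-1-en-1-yl trifluoromethanesulfonate
Conditions: KN(SiMe3)2 (2.2 equiv), THF, −78 °C; PhNTf2, −78 → 0 °C
Reagents that add atoms: N-phenylbis(trifluoromethanesulfonimide) O=S(=O)(N(c1ccccc1)S(=O)(=O)C(F)(F)F)C(F)(F)F
Why: Kinetic deprotonation with the hindered silylamide (one equivalent for the alkoxide, one for the enolate) should occur at the C4 methylene and not at the C2 methine, and O-sulfonylation of the enolate (enol triflate formation) gives the C3=C4 triflate, the tertiary alkoxide being too hindered to react.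

Step 15
Reactants: 23 2-bromoprop-2-en-1-ol
Product: 24 [(2-bromoprop-2-en-1-yl)oxy](tert-butyl)dimethylsilane
Conditions: t-BuMe2SiCl, imidazole, CH2Cl2, rt
Reagents that add atoms: tert-butyl(chloro)dimethylsilane CC(C)(C)[Si](C)(C)Cl
Why: Silylation of a primary allylic alcohol with a silyl chloride and imidazole is routine and gives the coupling partner (no stereocentre).

Step 16
Reactants: 22 the enol triflate; 24 [(2-bromoprop-2-en-1-yl)oxy](tert-butyl)dimethylsilane
Product: 27 diene: ring as in 22 with 3-[(tert-butyldimethylsilyl)oxy]prop-1-en-2-yl in place of the triflate group at C3, via alkenyllithium 25 (not isolated), via alkenylzinc bromide 26 (not isolated)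
Conditions: 24, t-BuLi (2 equiv), Et2O, −78 °C; ZnBr2, THF, −78 → 0 °C; then 22, Pd(PPh3)4 (5 mol%), THF, rt → 45 °C
Reagents that add atoms: none
Why: Negishi coupling: bromine–lithium exchange and transmetalation to zinc give an alkenylzinc that should couple with the enol triflate under zerovalent palladium catalysis to the 2,3-disubstituted 1,3-diene.

Step 17
Reactants: 27 the 1,3-diene
Product: 28 (Z)-alkylidene sulfone: ring centres as in 21, C3 carrying =C(CH3)CH2OSiMe2t-Bu with CH2OSi cis to C2
Conditions: (η6-naphthalene)Cr(CO)3 (20 mol%), H2 (50 atm), THF, 45 °C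
Reagents that add atoms: none
Why: 1,4-Hydrogenation of a conjugated diene catalysed by an arene chromium tricarbonyl complex adds both hydrogen atoms to the termini of the s-cis diene (C4 and the exocyclic CH2), so the new C3=C bond should form with the new methyl cis to C4 and CH2OSi cis to C2 ((Z)-alkene), while the sulfone and silyl ethers are not reduced.

Step 18
Reactants: 28 the (Z)-alkylidene sulfone; 29 (2E,6E)-farnesyl bromide
Product: 30 farnesylated sulfone: as 28 with the C1 substituent CH(SO2Ph)CH2CH=C(CH3)… (all-E chain, mixture at the sulfone carbon)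
Conditions: n-BuLi (2.1 equiv), THF–HMPA, −78 °C; then 29, −78 → −20 °C
Reagents that add atoms: none
Why: Sulfone alkylation (Julia-type C–C coupling): the second equivalent of n-BuLi generates the α-sulfonyl carbanion next to the lithium alkoxide, and its SN2 reaction with the primary allylic bromide should attach the chain with both (E)-double bonds unchanged; the new sulfone-bearing stereocentre is removed in step 19.

Step 19
Reactants: 30 the farnesylated sulfone
Product: 31 bis-silyl ether of the triol: C1 carrying the complete (3E,7E)-4,8,12-trimethyltrideca-3,7,11-trienyl chain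
Conditions: sodium amalgam (6% Na), Na2HPO4, MeOH–THF, −20 °C → rt
Reagents that add atoms: none
Why: Reductive desulfonylation with buffered sodium amalgam should cleave the C–S bond by electron transfer and leaves the isolated alkenes, the allylic silyl ether and the tertiary alcohol untouched.

Step 20
Reactants: 31 the bis-silyl ether
Product: 32 triol: the C6 tertiary alcohol, the 3-hydroxypropyl group at C2 and the (Z)-allylic primary alcohol at C3
Conditions: Bu4NF, THF, 0 °C → rt
Reagents that add atoms: none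
Why: Fluoride-mediated desilylation should cleave both primary silyl ethers without affecting the alkenes or the tertiary alcohol.

Step 21
Reactants: 32 the triol
Product: 33 iridal
Conditions: activated MnO2, CH2Cl2, rt, dark
Reagents that add atoms: none
Why: Activated MnO2 oxidises allylic alcohols selectively, so only the allylic primary alcohol should be converted into the conjugated aldehyde, with retention of the (Z)-geometry and without touching the saturated primary and the tertiary alcohol.

## Compound list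

1 | δ-valerolactone (tetrahydro-2H-pyran-2-one) | O=C1CCCCO1 | starting material
2 | potassium 5-hydroxypentanoate | [K+].[O-]C(=O)CCCCO | intermediate
3 | tert-butyldiphenylsilyl 5-[(tert-butyldiphenylsilyl)oxy]pentanoate | CC(C)(C)[Si](OCCCCC(=O)O[Si](c1ccccc1)(c1ccccc1)C(C)(C)C)(c1ccccc1)c1ccccc1 | intermediate
4 | 5-[(tert-butyldiphenylsilyl)oxy]pentanoic acid | OC(=O)CCCCO[Si](c1ccccc1)(c1ccccc1)C(C)(C)C | intermediate
5 | (R)-4-benzyl-1,3-oxazolidin-2-one | O=C1N[C@H](Cc2ccccc2)CO1 | starting material
6 | 5-[(tert-butyldiphenylsilyl)oxy]pentanoic pivalic anhydride | CC(C)(C)C(=O)OC(=O)CCCCO[Si](c1ccccc1)(c1ccccc1)C(C)(C)C | intermediate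
7 | (R)-4-benzyl-3-{5-[(tert-butyldiphenylsilyl)oxy]pentanoyl}-1,3-oxazolidin-2-one | O=C(CCCCO[Si](c1ccccc1)(c1ccccc1)C(C)(C)C)N1[C@H](Cc2ccccc2)COC1=O | intermediate
8 | 2-(2-bromoethyl)-2-methyl-1,3-dioxolane | CC1(CCBr)OCCO1 | starting material
9 | [2-(2-methyl-1,3-dioxolan-2-yl)ethyl]magnesium bromide | CC1(CC[Mg]Br)OCCO1 | intermediate
10 | 3-(2-methyl-1,3-dioxolan-2-yl)propanal | CC1(CCC=O)OCCO1 | intermediate
11 | dibutylboron (Z)-enolate of 7 | CCCCB(CCCC)O/C(=C\CCCO[Si](c1ccccc1)(c1ccccc1)C(C)(C)C)N1[C@H](Cc2ccccc2)COC1=O | intermediate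
12 | (R)-4-benzyl-3-[(2R,3S)-2-{3-[(tert-butyldiphenylsilyl)oxy]propyl}-3-hydroxy-5-(2-methyl-1,3-dioxolan-2-yl)pentanoyl]-1,3-oxazolidin-2-one | O=C(N1[C@H](Cc2ccccc2)COC1=O)[C@H](CCCO[Si](c1ccccc1)(c1ccccc1)C(C)(C)C)[C@@H](O)CCC1(C)OCCO1 | intermediate
13 | (2R,3S)-2-{3-[(tert-butyldiphenylsilyl)oxy]propyl}-3-hydroxy-N-methoxy-N-methyl-5-(2-methyl-1,3-dioxolan-2-yl)pentanamide | CON(C)C(=O)[C@H](CCCO[Si](c1ccccc1)(c1ccccc1)C(C)(C)C)[C@@H](O)CCC1(C)OCCO1 | intermediate
14 | (2R,3S)-2-{3-[(tert-butyldiphenylsilyl)oxy]propyl}-N-methoxy-N-methyl-5-(2-methyl-1,3-dioxolan-2-yl)-3-[(triethylsilyl)oxy]pentanamide | CON(C)C(=O)[C@H](CCCO[Si](c1ccccc1)(c1ccccc1)C(C)(C)C)[C@@H](O[Si](CC)(CC)CC)CCC1(C)OCCO1 | intermediate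
15 | (2R,3S)-2-{3-[(tert-butyldiphenylsilyl)oxy]propyl}-5-(2-methyl-1,3-dioxolan-2-yl)-3-[(triethylsilyl)oxy]pentanal | O=C[C@H](CCCO[Si](c1ccccc1)(c1ccccc1)C(C)(C)C)[C@@H](O[Si](CC)(CC)CC)CCC1(C)OCCO1 | intermediate
16 | (3S,4S)-3-{3-[(tert-butyldiphenylsilyl)oxy]propyl}-6-(2-methyl-1,3-dioxolan-2-yl)-4-[(triethylsilyl)oxy]hex-1-yne | C#C[C@H](CCCO[Si](c1ccccc1)(c1ccccc1)C(C)(C)C)[C@@H](O[Si](CC)(CC)CC)CCC1(C)OCCO1 | intermediate
17 | (1E,3R,4S)-3-{3-[(tert-butyldiphenylsilyl)oxy]propyl}-2-iodo-6-(2-methyl-1,3-dioxolan-2-yl)-1-(phenylsulfonyl)-4-[(triethylsilyl)oxy]hex-1-ene | I/C(=C/S(=O)(=O)c1ccccc1)[C@H](CCCO[Si](c1ccccc1)(c1ccccc1)C(C)(C)C)[C@@H](O[Si](CC)(CC)CC)CCC1(C)OCCO1 | intermediate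
18 | (1Z,3S,4S)-3-{3-[(tert-butyldiphenylsilyl)oxy]propyl}-2-methyl-6-(2-methyl-1,3-dioxolan-2-yl)-1-(phenylsulfonyl)-4-[(triethylsilyl)oxy]hex-1-ene | C/C(=C/S(=O)(=O)c1ccccc1)[C@H](CCCO[Si](c1ccccc1)(c1ccccc1)C(C)(C)C)[C@@H](O[Si](CC)(CC)CC)CCC1(C)OCCO1 | intermediate
19 | (5S,6S,7Z)-6-{3-[(tert-butyldiphenylsilyl)oxy]propyl}-5-hydroxy-7-methyl-8-(phenylsulfonyl)oct-7-en-2-one | C/C(=C/S(=O)(=O)c1ccccc1)[C@H](CCCO[Si](c1ccccc1)(c1ccccc1)C(C)(C)C)[C@@H](O)CCC(C)=O | intermediate
20 | (1S,2S,3S,4S)-3-{3-[(tert-butyldiphenylsilyl)oxy]propyl}-1,2-dimethyl-2-[(phenylsulfonyl)methyl]cyclohexane-1,4-diol | O=S(=O)(C[C@@]1(C)[C@H](CCCO[Si](c2ccccc2)(c2ccccc2)C(C)(C)C)[C@@H](O)CC[C@]1(C)O)c1ccccc1 | intermediate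
21 | (2S,3S,4S)-2-{3-[(tert-butyldiphenylsilyl)oxy]propyl}-4-hydroxy-3,4-dimethyl-3-[(phenylsulfonyl)methyl]cyclohexan-1-one | O=S(=O)(C[C@@]1(C)[C@H](CCCO[Si](c2ccccc2)(c2ccccc2)C(C)(C)C)C(=O)CC[C@]1(C)O)c1ccccc1 | intermediate
22 | (4S,5S,6S)-6-{3-[(tert-butyldiphenylsilyl)oxy]propyl}-4-hydroxy-4,5-dimethyl-5-[(phenylsulfonyl)methyl]cyclohex-1-en-1-yl trifluoromethanesulfonate | O=S(=O)(C[C@@]1(C)[C@H](CCCO[Si](c2ccccc2)(c2ccccc2)C(C)(C)C)C(OS(=O)(=O)C(F)(F)F)=CC[C@]1(C)O)c1ccccc1 | intermediate
23 | 2-bromoprop-2-en-1-ol | OCC(Br)=C | starting material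
24 | [(2-bromoprop-2-en-1-yl)oxy](tert-butyl)dimethylsilane | C=C(Br)CO[Si](C)(C)C(C)(C)C | intermediate
25 | {3-[(tert-butyldimethylsilyl)oxy]prop-1-en-2-yl}lithium | [Li]C(=C)CO[Si](C)(C)C(C)(C)C | intermediate
26 | {3-[(tert-butyldimethylsilyl)oxy]prop-1-en-2-yl}zinc bromide | Br[Zn]C(=C)CO[Si](C)(C)C(C)(C)C | intermediate
27 | diene: ring as 22 with 3-[(tert-butyldimethylsilyl)oxy]prop-1-en-2-yl at the former triflate carbon | O=S(=O)(C[C@@]1(C)[C@H](CCCO[Si](c2ccccc2)(c2ccccc2)C(C)(C)C)C(C(=C)CO[Si](C)(C)C(C)(C)C)=CC[C@]1(C)O)c1ccccc1 | intermediate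
28 | (Z)-alkylidene sulfone: ring centres as 21, C3 carrying =C(CH3)CH2OSiMe2t-Bu with CH2OSi cis to C2 | O=S(=O)(C[C@@]1(C)[C@H](CCCO[Si](c2ccccc2)(c2ccccc2)C(C)(C)C)/C(=C(/C)CO[Si](C)(C)C(C)(C)C)CC[C@]1(C)O)c1ccccc1 | intermediate
29 | (2E,6E)-farnesyl bromide ((2E,6E)-1-bromo-3,7,11-trimethyldodeca-2,6,10-triene) | BrC/C=C(\C)CC/C=C(\C)CCC=C(C)C | starting material
30 | farnesylated sulfone: as 28 with CH(SO2Ph)–farnesyl at C1 (mixture at the sulfone carbon) | CC(C)=CCC/C(C)=C/CC/C(C)=C/CC(S(=O)(=O)c1ccccc1)[C@@]1(C)[C@H](CCCO[Si](c2ccccc2)(c2ccccc2)C(C)(C)C)/C(=C(/C)CO[Si](C)(C)C(C)(C)C)CC[C@]1(C)O | intermediate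
31 | bis-silyl ether of triol 32 (primary tert-butyldiphenylsilyl ether, allylic tert-butyldimethylsilyl ether) | CC(C)=CCC/C(C)=C/CC/C(C)=C/CC[C@@]1(C)[C@H](CCCO[Si](c2ccccc2)(c2ccccc2)C(C)(C)C)/C(=C(/C)CO[Si](C)(C)C(C)(C)C)CC[C@]1(C)O | intermediate
32 | triol: (Z)-allylic alcohol corresponding to iridal (aldehyde reduced to CH2OH) | CC(C)=CCC/C(C)=C/CC/C(C)=C/CC[C@@]1(C)[C@H](CCCO)/C(=C(/C)CO)CC[C@]1(C)O | intermediate
33 | iridal | CC(C)=CCC/C(C)=C/CC/C(C)=C/CC[C@@]1(C)[C@H](CCCO)/C(=C(/C)C=O)CC[C@]1(C)O | target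

## Step count and risks

Total step count: 21. Longest linear sequence: 19 steps (steps 1, 2, 4–14, 16–21); steps 3 and 15 prepare side fragments.

Steps most likely to fail:

Step 12 (key cyclisation). The vinyl sulfone may be reduced by electron transfer before the ketone; this would scramble the alkene geometry and remove the allylic-strain control at C1, or lead to simple conjugate reduction. Face selectivity at the ketyl carbon C6 may also be incomplete. The fallback generates the C6 radical without a strong reductant. It sets out from 19: silylation with t-BuMe2SiOTf and Et3N (CH2Cl2, −78 → 0 °C) gives the silyl enol ether F1, in which the C3 hydroxyl is silylated as well; either enol ether regioisomer leads to the same radical. A hydrogen-atom-transfer radical cyclisation (Fe(acac)3 with trivalent iron, PhSiH3, EtOH, 60 °C; Mukaiyama-type reductive olefin coupling of a silyl enol ether with a vinyl sulfone) gives the bis-silyl ether F2, with the bulky silyloxy group expected in the equatorial position. Aqueous HF in MeCN removes both tert-butyldimethylsilyl groups, keeps the primary tert-butyldiphenylsilyl ether, and returns to the route at 20.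

Step 17 (1,4-hydrogenation). The hindered 2,3-disubstituted diene may not reach the chromium-bound s-cis form, so that turnover is absent, or double-bond migration may compete. The fallback gives up stereospecificity for a transposition with separation. It sets out from ketone 21: addition of isopropenylmagnesium bromide in the presence of CeCl3 (THF, −78 °C) gives the tertiary allylic alcohol F3. A 1,3-transposition of the allylic hydroxyl catalysed by Ph3SiOReO3 (heptavalent rhenium, Et2O, −50 → 0 °C) gives the primary allylic alcohol F4 as a mixture of alkene isomers. The (Z)-isomer is separated, and the other isomer is re-equilibrated with the same catalyst. Silylation with t-BuMe2SiCl and imidazole returns to the route at 28.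

Step 16 (Negishi coupling). Oxidative addition and transmetalation at the hindered enol triflate may be slow, the alkenylzinc may lose the β-silyloxy group, or it may be protonated by the tertiary alcohol. The fallback reverses the polarity of the coupling. It sets out from 22: Miyaura borylation (B2pin2, Pd(dppf)Cl2, KOAc, dioxane, 80 °C) gives the alkenyl pinacol boronate F5. Suzuki–Miyaura coupling of this boronate with bromide 24 (Pd(PPh3)4, aq. K3PO4, THF, 60 °C) returns to the route at 27.

Further compounds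
F1 | step 12 | silyl enol ether of 19 with the C3 hydroxyl silylated (terminal enol ether shown) | C/C(=C/S(=O)(=O)c1ccccc1)[C@H](CCCO[Si](c1ccccc1)(c1ccccc1)C(C)(C)C)[C@@H](O[Si](C)(C)C(C)(C)C)CCC(=C)O[Si](C)(C)C(C)(C)C
F2 | step 12 | C3,C6-bis(tert-butyldimethylsilyl) ether of 20 | O=S(=O)(C[C@@]1(C)[C@H](CCCO[Si](c2ccccc2)(c2ccccc2)C(C)(C)C)[C@@H](O[Si](C)(C)C(C)(C)C)CC[C@]1(C)O[Si](C)(C)C(C)(C)C)c1ccccc1
F3 | step 17 | tertiary allylic alcohol from 21 by isopropenyl addition (configuration at C3 not defined) | O=S(=O)(C[C@@]1(C)[C@H](CCCO[Si](c2ccccc2)(c2ccccc2)C(C)(C)C)C(O)(C(C)=C)CC[C@]1(C)O)c1ccccc1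
F4 | step 17 | transposed primary allylic alcohol (mixture of alkene isomers) | O=S(=O)(C[C@@]1(C)[C@H](CCCO[Si](c2ccccc2)(c2ccccc2)C(C)(C)C)C(=C(C)CO)CC[C@]1(C)O)c1ccccc1
F5 | step 16 | alkenyl pinacol boronate from 22 | O=S(=O)(C[C@@]1(C)[C@H](CCCO[Si](c2ccccc2)(c2ccccc2)C(C)(C)C)C(B2OC(C)(C)C(C)(C)O2)=CC[C@]1(C)O)c1ccccc1
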